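**Retrosynthetic overview**
- The ten-membered carbocycle and the trans γ-lactone are closed together at the end by an intramolecular chromium-mediated allylation (C6–C7) of a Z-enal carrying a 2-(bromomethyl)enoate; the bromide comes from cross-metathesis of a C7 vinyl group.
- The 3(2H)-furanone and its quaternary C10 come from a gold-catalysed carbonyl–yne cyclisation with a 1,2-shift of the C9 chain from C1 to C10 in an α-hydroxy-α-alkynyl methyl ketone (C9–C1 bond becomes C9–C10).
- That ketol comes from Felkin–Anh addition of an acetyl-anion equivalent (ethyl vinyl ether) to an α-silyloxy ynone; C8/C9 come from a syn boron aldol of the ynone with acrolein, and the ester from (R)-2-methylbutanoic acid.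
- The ynone comes from the (Z)-enynol (C2–C6, C15) and methyl glycolate (C1, C9).
- Ring order: furanone first (step 7), then carbocycle and lactone in one operation (step 11).

Assumption: (Z)-3-methylpent-2-en-4-yn-1-ol and (R)-2-methylbutanoic acid are bought as such; locants C1–C15 are the germacrane positions of the target (C1 ketone, C3/C10 ring-oxygen carbons, C6 lactone carbinol, C8 ester, C9 hydroxyl).

**Route**

Step 1
Reactants: 1 (Z)-3-methylpent-2-en-4-yn-1-ol
Product: 2 (Z)-tert-butyl(dimethyl)[(3-methylpent-2-en-4-yn-1-yl)oxy]silane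
Conditions: TBSCl, imidazole, DMF, 0 °C to rt
Reagents that add atoms: tert-butyldimethylsilyl chloride (TBSCl), CC(C)(C)[Si](C)(C)Cl
Why: Imidazole-promoted O-silylation masks the allylic alcohol (future C6–O) for the organometallic steps; no stereocentre is involved.

Step 2
Reactants: 3 methyl glycolate
Product: 4 methyl 2-[(tert-butyldimethylsilyl)oxy]acetate
Conditions: TBSCl, imidazole, DMF, 0 °C to rt
Reagents that add atoms: tert-butyldimethylsilyl chloride (TBSCl), CC(C)(C)[Si](C)(C)Cl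
Why: O-silylation gives a non-chelating C9–O group, which is needed for the Felkin–Anh addition in step 6.

Step 3
Reactants: 2 (Z)-tert-butyl(dimethyl)[(3-methylpent-2-en-4-yn-1-yl)oxy]silane; 4 methyl 2-[(tert-butyldimethylsilyl)oxy]acetate
Product: 6 (Z)-1,7-bis[(tert-butyldimethylsilyl)oxy]-5-methylhept-5-en-3-yn-2-one, via lithium acetylide 5 (not isolated)
Conditions: n-BuLi, THF, −78 °C; BF3·OEt2; then 4, −78 °C; aq NH4Cl
Reagents that add atoms: none
Why: Yamaguchi–Hirao ynone synthesis: the BF3-activated acetylide adds once to the methyl ester and the ketone is released only on work-up, so no double addition occurs.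

Step 4
Reactants: 6 (Z)-1,7-bis[(tert-butyldimethylsilyl)oxy]-5-methylhept-5-en-3-yn-2-one; 7 acrolein
Product: 9 (3S,4R,8Z)-4,10-bis[(tert-butyldimethylsilyl)oxy]-3-hydroxy-8-methyldeca-1,8-dien-6-yn-5-one, via Z boron enolate 8 (not isolated)
Conditions: (+)-Ipc2BOTf, i-Pr2NEt, CH2Cl2, −78 °C; acrolein, −78 to −20 °C; pH 7 buffer/MeOH
Reagents that add atoms: none
Why: Reagent-controlled Paterson boron aldol: enolisation is possible only toward CH2OTBS and gives the Z enolate 8, whose Zimmerman–Traxler chair gives the syn adduct, with the Ipc ligands directing attack to the re face of acrolein (8S,9R; the antipodal reagent gives the enantiomer, and any minor enantiomer is removed after step 5 as a diastereomer).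

Step 5
Reactants: 9 (3S,4R,8Z)-4,10-bis[(tert-butyldimethylsilyl)oxy]-3-hydroxy-8-methyldeca-1,8-dien-6-yn-5-one; 10 (R)-2-methylbutanoic acid
Product: 11 (3S,4R,8Z)-4,10-bis[(tert-butyldimethylsilyl)oxy]-8-methyl-5-oxodeca-1,8-dien-6-yn-3-yl (2R)-2-methylbutanoate
Conditions: DIC, DMAP (cat.), CH2Cl2, 0 °C to rt
Reagents that add atoms: none
Why: Steglich esterification installs the C8 ester of the target early and without touching a stereocentre; the enantiopure acyl group turns any ent-aldol into a separable diastereomer.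

Step 6
Reactants: 11 (3S,4R,8Z)-4,10-bis[(tert-butyldimethylsilyl)oxy]-8-methyl-5-oxodeca-1,8-dien-6-yn-3-yl (2R)-2-methylbutanoate; 12 ethyl vinyl ether
Product: 15 (3S,4R,5R,8Z)-5-acetyl-4,10-bis[(tert-butyldimethylsilyl)oxy]-5-hydroxy-8-methyldeca-1,8-dien-6-yn-3-yl (2R)-2-methylbutanoate, via 1-ethoxyvinyllithium 13 (not isolated), via enol ether adduct 14 (not isolated)
Conditions: 12, t-BuLi, THF, −78 to 0 °C; CeCl3, −78 °C; then 11, −78 °C; 0.5 M aq HCl, THF, 0 °C
Reagents that add atoms: water, O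
Why: The organocerium acetyl-anion equivalent adds 1,2 to the ynone in preference to the ester, and polar Felkin–Anh control (non-chelating α-OTBS anti to the nucleophile) sets the C1 carbinol as (R); acid work-up hydrolyses the enol ether to the methyl ketone.

Step 7
Reactants: 15 (3S,4R,5R,8Z)-5-acetyl-4,10-bis[(tert-butyldimethylsilyl)oxy]-5-hydroxy-8-methyldeca-1,8-dien-6-yn-3-yl (2R)-2-methylbutanoate
Product: 17 (1R,2S)-1-[(tert-butyldimethylsilyl)oxy]-1-{(2R)-5-[(2Z)-4-[(tert-butyldimethylsilyl)oxy]but-2-en-2-yl]-2-methyl-3-oxo-2,3-dihydrofuran-2-yl}but-3-en-2-yl (2R)-2-methylbutanoate, via aurated furanylium zwitterion 16 (not isolated)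
Conditions: AuCl3 (5 mol %), CH2Cl2, 23 °C
Reagents that add atoms: none
Why: Proposed new method: trivalent gold activates the alkyne, the acetyl oxygen closes 5-endo-dig onto C3 to give the planar oxocarbenium 16, and C9 (the only group on C1 that can migrate, and an α-oxygenated carbon of good migratory aptitude) shifts suprafacially with retention from C1 to C10 while the C1–OH becomes the C1 ketone and protodeauration releases the catalyst, so C9 stays on the ring face it occupied and (1R) is relayed to (10R); the closest known reaction type is the gold- or platinum-catalysed heterocyclisation/1,2-alkyl migration of 2-hydroxy-2-alkynyl ketones to 3(2H)-furanones (an α-ketol-type shift), not yet shown for a stereogenic O-substituted migrating carbon on a conjugated Z-enyne or as a chirality relay to a quaternary C–O centre.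

Step 8
Reactants: 17 (1R,2S)-1-[(tert-butyldimethylsilyl)oxy]-1-{(2R)-5-[(2Z)-4-[(tert-butyldimethylsilyl)oxy]but-2-en-2-yl]-2-methyl-3-oxo-2,3-dihydrofuran-2-yl}but-3-en-2-yl (2R)-2-methylbutanoate
Product: 18 (1R,2S)-1-hydroxy-1-{(2R)-5-[(2Z)-4-hydroxybut-2-en-2-yl]-2-methyl-3-oxo-2,3-dihydrofuran-2-yl}but-3-en-2-yl (2R)-2-methylbutanoate
Conditions: HF·pyridine, pyridine/THF, 0 °C to rt
Reagents that add atoms: none
Why: Buffered fluoride desilylation frees both alcohols without base, so the ester does not migrate and the β-hydroxy furanone does not undergo retro-aldol cleavage.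

Step 9
Reactants: 18 (1R,2S)-1-hydroxy-1-{(2R)-5-[(2Z)-4-hydroxybut-2-en-2-yl]-2-methyl-3-oxo-2,3-dihydrofuran-2-yl}but-3-en-2-yl (2R)-2-methylbutanoate; 19 methyl 2-(bromomethyl)acrylate
Product: 20 methyl (2Z,4S,5R)-2-(bromomethyl)-5-hydroxy-5-{(2R)-5-[(2Z)-4-hydroxybut-2-en-2-yl]-2-methyl-3-oxo-2,3-dihydrofuran-2-yl}-4-{[(2R)-2-methylbutanoyl]oxy}pent-2-enoate
Conditions: 19 (5 equiv), second-generation Hoveyda–Grubbs catalyst (10 mol %), CH2Cl2, 40 °C
Reagents that add atoms: none
Why: Olefin cross-metathesis: the terminal vinyl group is the only alkene that is neither conjugated nor trisubstituted, and with excess 1,1-disubstituted acrylate it gives the enoate with the ester trans to C8 (this geometry is not stereo-determining later).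

Step 10
Reactants: 20 methyl (2Z,4S,5R)-2-(bromomethyl)-5-hydroxy-5-{(2R)-5-[(2Z)-4-hydroxybut-2-en-2-yl]-2-methyl-3-oxo-2,3-dihydrofuran-2-yl}-4-{[(2R)-2-methylbutanoyl]oxy}pent-2-enoate
Product: 21 methyl (2Z,4S,5R)-2-(bromomethyl)-5-hydroxy-5-{(2R)-2-methyl-3-oxo-5-[(2Z)-4-oxobut-2-en-2-yl]-2,3-dihydrofuran-2-yl}-4-{[(2R)-2-methylbutanoyl]oxy}pent-2-enoate
Conditions: TEMPO (10 mol %), PhI(OAc)2, CH2Cl2, rt
Reagents that add atoms: none
Why: Oxoammonium oxidation takes the primary allylic alcohol to the enal and leaves the hindered secondary C9–OH; the neutral conditions keep the Z geometry needed for ring closure.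

Step 11
Reactants: 21 methyl (2Z,4S,5R)-2-(bromomethyl)-5-hydroxy-5-{(2R)-2-methyl-3-oxo-5-[(2Z)-4-oxobut-2-en-2-yl]-2,3-dihydrofuran-2-yl}-4-{[(2R)-2-methylbutanoyl]oxy}pent-2-enoate
Product: 23 CNP0146060.1 [(4Z,6R,7S,8S,9R,10R)-9-hydroxy-1-oxo-3,10-epoxygermacra-2,4,11(13)-trien-12,6-olid-8-yl (2R)-2-methylbutanoate], via hydroxy ester 22 (not isolated)
Conditions: CrCl2 (8 equiv), THF/DMF, rt, 2 mM (slow addition); aq NH4Cl; then TsOH·H2O (cat.), CH2Cl2, rt
Reagents that add atoms: none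
Why: Intramolecular Nozaki–Hiyama-type (Barbier) 2-(alkoxycarbonyl)allylation: divalent chromium inserts into the allylic bromide and C7 adds to the C6 aldehyde through a six-membered chair whose anti mode gives trans H6/H7, while C9 (part of the tether) must sit gauche to the new bond so that the face with H8 anti and the acyloxy group inside reacts, giving (6R,7S); the C6 oxygen then lactonises onto the methyl ester.

**Compound list**

1 | (Z)-3-methylpent-2-en-4-yn-1-ol | C#C/C(C)=C\CO | starting material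
2 | (Z)-tert-butyl(dimethyl)[(3-methylpent-2-en-4-yn-1-yl)oxy]silane | C#C/C(C)=C\CO[Si](C)(C)C(C)(C)C | intermediate
3 | methyl glycolate | COC(=O)CO | starting material
4 | methyl 2-[(tert-butyldimethylsilyl)oxy]acetate | COC(=O)CO[Si](C)(C)C(C)(C)C | intermediate
5 | lithium acetylide of 2 | [Li]C#C/C(C)=C\CO[Si](C)(C)C(C)(C)C | intermediate (not isolated)
6 | (Z)-1,7-bis[(tert-butyldimethylsilyl)oxy]-5-methylhept-5-en-3-yn-2-one | CC(C)(C)[Si](C)(C)OCC(=O)C#C/C(C)=C\CO[Si](C)(C)C(C)(C)C | intermediate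
7 | acrolein | C=CC=O | starting material
8 | Z diisopinocampheylboron enolate of 6 | CC(C)(C)[Si](C)(C)O/C=C(\OB([C@H]1C[C@H]2C[C@@H]([C@@H]1C)C2(C)C)[C@H]1C[C@H]2C[C@@H]([C@@H]1C)C2(C)C)C#C/C(C)=C\CO[Si](C)(C)C(C)(C)C | intermediate (not isolated)
9 | (3S,4R,8Z)-4,10-bis[(tert-butyldimethylsilyl)oxy]-3-hydroxy-8-methyldeca-1,8-dien-6-yn-5-one | C=C[C@H](O)[C@@H](O[Si](C)(C)C(C)(C)C)C(=O)C#C/C(C)=C\CO[Si](C)(C)C(C)(C)C | intermediate
10 | (R)-2-methylbutanoic acid | CC[C@@H](C)C(=O)O | starting material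
11 | (3S,4R,8Z)-4,10-bis[(tert-butyldimethylsilyl)oxy]-8-methyl-5-oxodeca-1,8-dien-6-yn-3-yl (2R)-2-methylbutanoate | C=C[C@H](OC(=O)[C@H](C)CC)[C@@H](O[Si](C)(C)C(C)(C)C)C(=O)C#C/C(C)=C\CO[Si](C)(C)C(C)(C)C | intermediate
12 | ethyl vinyl ether | C=COCC | starting material
13 | 1-ethoxyvinyllithium (used as its CeCl3 complex) | [Li]C(=C)OCC | intermediate (not isolated)
14 | (3S,4R,5R,8Z)-4,10-bis[(tert-butyldimethylsilyl)oxy]-5-(1-ethoxyvinyl)-5-hydroxy-8-methyldeca-1,8-dien-6-yn-3-yl (2R)-2-methylbutanoate | C=C[C@H](OC(=O)[C@H](C)CC)[C@@H](O[Si](C)(C)C(C)(C)C)[C@@](O)(C(=C)OCC)C#C/C(C)=C\CO[Si](C)(C)C(C)(C)C | intermediate (not isolated)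
15 | (3S,4R,5R,8Z)-5-acetyl-4,10-bis[(tert-butyldimethylsilyl)oxy]-5-hydroxy-8-methyldeca-1,8-dien-6-yn-3-yl (2R)-2-methylbutanoate | C=C[C@H](OC(=O)[C@H](C)CC)[C@@H](O[Si](C)(C)C(C)(C)C)[C@@](O)(C(C)=O)C#C/C(C)=C\CO[Si](C)(C)C(C)(C)C | intermediate
16 | C-aurated 3-hydroxy-2-methyl-3H-furanylium zwitterion (oxocarbenium at C10, AuCl3 on C2) | C=C[C@H](OC(=O)[C@H](C)CC)[C@@H](O[Si](C)(C)C(C)(C)C)[C@@]1(O)C(C)=[O+]C(/C(C)=C\CO[Si](C)(C)C(C)(C)C)=C1[Au-](Cl)(Cl)Cl | intermediate (not isolated)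
17 | (1R,2S)-1-[(tert-butyldimethylsilyl)oxy]-1-{(2R)-5-[(2Z)-4-[(tert-butyldimethylsilyl)oxy]but-2-en-2-yl]-2-methyl-3-oxo-2,3-dihydrofuran-2-yl}but-3-en-2-yl (2R)-2-methylbutanoate | C=C[C@H](OC(=O)[C@H](C)CC)[C@@H](O[Si](C)(C)C(C)(C)C)[C@@]1(C)OC(/C(C)=C\CO[Si](C)(C)C(C)(C)C)=CC1=O | intermediate
18 | (1R,2S)-1-hydroxy-1-{(2R)-5-[(2Z)-4-hydroxybut-2-en-2-yl]-2-methyl-3-oxo-2,3-dihydrofuran-2-yl}but-3-en-2-yl (2R)-2-methylbutanoate | C=C[C@H](OC(=O)[C@H](C)CC)[C@@H](O)[C@@]1(C)OC(/C(C)=C\CO)=CC1=O | intermediate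
19 | methyl 2-(bromomethyl)acrylate | C=C(CBr)C(=O)OC | starting material
20 | methyl (2Z,4S,5R)-2-(bromomethyl)-5-hydroxy-5-{(2R)-5-[(2Z)-4-hydroxybut-2-en-2-yl]-2-methyl-3-oxo-2,3-dihydrofuran-2-yl}-4-{[(2R)-2-methylbutanoyl]oxy}pent-2-enoate | COC(=O)/C(CBr)=C/[C@H](OC(=O)[C@H](C)CC)[C@@H](O)[C@@]1(C)OC(/C(C)=C\CO)=CC1=O | intermediate
21 | methyl (2Z,4S,5R)-2-(bromomethyl)-5-hydroxy-5-{(2R)-2-methyl-3-oxo-5-[(2Z)-4-oxobut-2-en-2-yl]-2,3-dihydrofuran-2-yl}-4-{[(2R)-2-methylbutanoyl]oxy}pent-2-enoate | COC(=O)/C(CBr)=C/[C@H](OC(=O)[C@H](C)CC)[C@@H](O)[C@@]1(C)OC(/C(C)=C\C=O)=CC1=O | intermediate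
22 | methyl (4Z,6R,7S,8S,9R,10R)-6,9-dihydroxy-8-{[(2R)-2-methylbutanoyl]oxy}-1-oxo-3,10-epoxygermacra-2,4,11(13)-trien-12-oate | COC(=O)C(=C)[C@H]1[C@H](O)/C=C(/C)C2=CC(=O)[C@](C)(O2)[C@H](O)[C@H]1OC(=O)[C@H](C)CC | intermediate (not isolated)
23 | CNP0146060.1, (4Z,6R,7S,8S,9R,10R)-9-hydroxy-1-oxo-3,10-epoxygermacra-2,4,11(13)-trien-12,6-olid-8-yl (2R)-2-methylbutanoate | C=C1C(=O)O[C@@H]2/C=C(/C)C3=CC(=O)[C@](C)(O3)[C@H](O)[C@@H](OC(=O)[C@H](C)CC)[C@@H]12 | target

**Step count and risks**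

Total steps: 11 (steps 1 and 2 run in parallel). Longest linear sequence: 10 steps (1, then 3 to 11).

The three steps most likely to fail:

Step 7 (the new gold cascade). The C9 carbon may migrate slowly, or the Z-enyne may divert the catalyst. Fallback in known chemistry, setting out from 15 and coming back at 17: a base-mediated acyloin (α-ketol) rearrangement under non-chelating conditions (DBU, toluene, 60 °C) reacts through the s-trans ketol conformer and so delivers C9 to the same face of C10. It gives the conjugated α′-hydroxy ynone F1, the thermodynamic sink of the equilibrium. The classical 5-endo-dig cycloisomerisation of α′-hydroxy ynones (Ph3PAuCl/AgOTf cat., CH2Cl2, or Et2NH, EtOH) then closes 17.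

Step 9 (cross-metathesis to a trisubstituted bromomethyl enoate next to a branched allylic ester). Fallback setting out from 17 and coming back at 20: Lemieux–Johnson cleavage (OsO4 cat., NMO; then NaIO4) of the terminal vinyl group, the only alkene not conjugated to the furanone, gives the aldehyde F2. A Morita–Baylis–Hillman reaction with methyl acrylate (DABCO) gives the allylic alcohol F3 as both C7 epimers; that centre is lost in the next operation. PBr3 (Et2O, −10 °C, SN2′) gives the bis-silylated (Z)-bromide F4, and aqueous HF in MeCN removes both silyl groups to return to 20.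

Step 11 (macrocyclisation; yield and the C6/C7 configuration rest on the ring-closing transition state). Fallback setting out from 20 and coming back at 22, and so 23: the bromide is exchanged for silicon (Me3SiSiMe3, Pd(PPh3)4 cat.) to give the allylsilane F5. The primary alcohol is oxidised as in step 10 to the enal F6. BF3·OEt2 (CH2Cl2, −78 °C, 1 mM) then promotes an intramolecular Hosomi–Sakurai addition through an open transition state; this closure needs no low-valent metal and its facial preference is set differently. The resulting hydroxy ester 22 is lactonised as before.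

Further compounds
F1 | step 7 | (3S,4R,5R,9Z)-4,11-bis[(tert-butyldimethylsilyl)oxy]-5-hydroxy-5,9-dimethyl-6-oxoundeca-1,9-dien-7-yn-3-yl (2R)-2-methylbutanoate | C=C[C@H](OC(=O)[C@H](C)CC)[C@@H](O[Si](C)(C)C(C)(C)C)[C@@](C)(O)C(=O)C#C/C(C)=C\CO[Si](C)(C)C(C)(C)C
F2 | step 9 | (1R,2R)-1-[(tert-butyldimethylsilyl)oxy]-1-{(2R)-5-[(2Z)-4-[(tert-butyldimethylsilyl)oxy]but-2-en-2-yl]-2-methyl-3-oxo-2,3-dihydrofuran-2-yl}-3-oxopropan-2-yl (2R)-2-methylbutanoate | O=C[C@H](OC(=O)[C@H](C)CC)[C@@H](O[Si](C)(C)C(C)(C)C)[C@@]1(C)OC(/C(C)=C\CO[Si](C)(C)C(C)(C)C)=CC1=O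
F3 | step 9 | Morita–Baylis–Hillman adduct of F2 with methyl acrylate (methyl 3-hydroxy-2-methylidene pentanoate, both C3 epimers) | C=C(C(=O)OC)C(O)[C@H](OC(=O)[C@H](C)CC)[C@@H](O[Si](C)(C)C(C)(C)C)[C@@]1(C)OC(/C(C)=C\CO[Si](C)(C)C(C)(C)C)=CC1=O
F4 | step 9 | bis(tert-butyldimethylsilyl) ether of 20 | COC(=O)/C(CBr)=C/[C@H](OC(=O)[C@H](C)CC)[C@@H](O[Si](C)(C)C(C)(C)C)[C@@]1(C)OC(/C(C)=C\CO[Si](C)(C)C(C)(C)C)=CC1=O
F5 | step 11 | allylsilane analogue of 20 (CH2SiMe3 in place of CH2Br) | COC(=O)/C(C[Si](C)(C)C)=C/[C@H](OC(=O)[C@H](C)CC)[C@@H](O)[C@@]1(C)OC(/C(C)=C\CO)=CC1=O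
F6 | step 11 | allylsilane analogue of 21 (CH2SiMe3 in place of CH2Br) | COC(=O)/C(C[Si](C)(C)C)=C/[C@H](OC(=O)[C@H](C)CC)[C@@H](O)[C@@]1(C)OC(/C(C)=C\C=O)=CC1=O
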